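The route rests on cutting the C2'–C3' and O1'–C2' bonds of the dihydrofuran fused to catechol ring B. Because C3' is a benzylic carbon ortho to O1', ring B can be unmasked as an ortho-quinone methide, and C2' (carrying the 4-oxygenated aryl group) is delivered as a one-carbon chiral sulfonium benzylide. One operation thus closes the ring, makes two bonds and sets both stereocentres (2'R,3'R). Its precursor is a racemic 2-(α-tosylbenzyl)phenol, two steps from 5-bromo-o-vanillin. The same tactic with the mirror-image ylide then builds the dihydrofuran on ring A. The stilbene is attached only after demethylation, so that no strong acid meets the alkene.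

Key step: step 4

Remark 1: both enantiomers of trans-2,5-dimethylthiolane (6 and 19) are treated as purchasable; otherwise each is two steps from the enantiomeric hexane-2,5-diol (dimesylate, then Na2S with double inversion).
Remark 2: the sense of induction is assigned from the established facial preference of benzylides of this thiolane toward aldehydes ((2R,5R) gives (S,S)-epoxides, which is the 2R sense in a dihydrobenzofuran). The configuration of 12 is to be confirmed through the anomalous scattering of bromine; if it proved opposite, salts 8 and 20 would be exchanged.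

Step 1
Reactants: 1 1-bromo-3,5-dimethoxybenzene; 2 5-bromo-2-hydroxy-3-methoxybenzaldehyde
Product: 4 rac-4-bromo-2-[(3,5-dimethoxyphenyl)(hydroxy)methyl]-6-methoxyphenol, via Grignard reagent 3 (not isolated)
Conditions: 1 (2.5 equiv), Mg turnings, THF, 40 °C; then 2, THF, 0 °C → rt; aq. NH4Cl
Reagents that add atoms: none
Why: Grignard addition in which the first equivalent of 3 deprotonates the phenol and the second adds to the aldehyde of the magnesium phenoxide; the aryl bromide of 2 does not exchange with an arylmagnesium halide at 0 °C, and the racemic carbinol centre is erased later.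

Step 2
Reactants: 4 rac-4-bromo-2-[(3,5-dimethoxyphenyl)(hydroxy)methyl]-6-methoxyphenol
Product: 5 rac-4-bromo-2-[(3,5-dimethoxyphenyl)(4-methylbenzenesulfonyl)methyl]-6-methoxyphenol
Conditions: p-TolSO2H (1.5 equiv, freshly liberated from its sodium salt), CH2Cl2, rt
Reagents that add atoms: p-toluenesulfinic acid, Cc1ccc(cc1)S(=O)O
Why: Acid-assisted SN1 substitution in which the ortho-hydroxybenzhydrol ionises through its protonated quinone methide and is captured at sulfur by the sulfinate, giving a bench-stable sulfone whose configuration is irrelevant.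

Step 3
Reactants: 6 (2R,5R)-2,5-dimethylthiolane; 7 4-methoxybenzyl bromide
Product: 8 (2R,5R)-1-[(4-methoxyphenyl)methyl]-2,5-dimethylthiolan-1-ium tetrafluoroborate
Conditions: 6 (1.1 equiv), AgBF4 (1.0 equiv), CH2Cl2, 0 °C → rt, dark; filtration, trituration with Et2O
Reagents that add atoms: silver tetrafluoroborate, [Ag+].F[B-](F)(F)F
Why: S-alkylation (SN2) of the sulfide by the benzylic bromide, driven by precipitation of AgBr and secured by the non-nucleophilic counter-ion, which cannot remove the labile 4-methoxybenzyl group again; the two faces of the twofold-symmetric sulfide are equivalent, so one sulfonium stereoisomer forms.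

Step 4
Reactants: 5 rac-4-bromo-2-[(3,5-dimethoxyphenyl)(4-methylbenzenesulfonyl)methyl]-6-methoxyphenol; 8 (2R,5R)-1-[(4-methoxyphenyl)methyl]-2,5-dimethylthiolan-1-ium tetrafluoroborate
Product: 12 (2R,3R)-5-bromo-3-(3,5-dimethoxyphenyl)-7-methoxy-2-(4-methoxyphenyl)-2,3-dihydro-1-benzofuran, via ring B ortho-quinone methide 9 (not isolated), via thiolanium benzylide 10 (not isolated), via phenoxide sulfonium betaine 11 (not isolated)
Conditions: 8 (1.5 equiv), Cs2CO3 (3 equiv), CH2Cl2/MeCN (4:1), −20 °C → rt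
Reagents that add atoms: none
Why: Cs2CO3 deprotonates the single phenol of 5, whose phenoxide expels p-toluenesulfinate (1,4-elimination) to give ortho-quinone methide 9, and reversibly deprotonates 8 at the benzylic carbon to the semi-stabilised ylide 10; the ylide carbon attacks the exocyclic carbon of 9 (conjugate addition, C2'–C3'), ring B rearomatises to betaine 11, and its phenoxide displaces the thiolane from C2' with inversion (O1'–C2'). The closest known reaction type is the formal (4+1) annulation of in situ ortho-quinone methides with sulfonium ylides to trans-2,3-dihydrobenzofurans, combined with benzylidene transfer from a chiral thiolanium ylide as practised in aldehyde epoxidation. The dihydrofuran closes by a 5-exo-tet SN2 substitution. C2' is controlled by the twofold-symmetric thiolane, whose ylide should react on the face away from the ring methyl group cis to the benzylidene carbon, the sense that gives (S,S)-epoxides from aldehydes and, after the inverting closure, 2'R here; C3' is controlled by the anti approach that keeps the two aryl groups apart in the open transition state and leads to the trans ring (3'R). The step needs trans selectivity, one ylide face and C- rather than O-benzylation: 5 has only one phenol, placed ortho to the sulfonyl-bearing carbon, sulfinate loss to the diaryl-stabilised quinone methide is fast and reversible so that 5 acts as a reservoir, and the aryl bromide and methyl ethers are inert to carbonate. Minor cis or enantiomeric material is to be removed at 12 by chromatography and crystallisation, because a cis isomer would later epimerise at C2' to the wrong trans enantiomer.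

Step 5
Reactants: 13 2-bromo-4,6-dimethoxybenzaldehyde
Product: 14 2-bromo-6-hydroxy-4-methoxybenzaldehyde
Conditions: BCl3 (1.2 equiv), CH2Cl2, −78 → 0 °C; H2O
Reagents that add atoms: none
Why: Chelation-controlled Lewis-acid ether cleavage, in which boron bound to the aldehyde oxygen cleaves only the adjacent 6-methoxy group through a six-membered chelate and leaves the 4-methoxy group and the bromide untouched.

Step 6
Reactants: 12 (2R,3R)-5-bromo-3-(3,5-dimethoxyphenyl)-7-methoxy-2-(4-methoxyphenyl)-2,3-dihydro-1-benzofuran; 14 2-bromo-6-hydroxy-4-methoxybenzaldehyde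
Product: 17 3-bromo-2-{[(2R,3R)-3-(3,5-dimethoxyphenyl)-7-methoxy-2-(4-methoxyphenyl)-2,3-dihydro-1-benzofuran-5-yl](hydroxy)methyl}-5-methoxyphenol (both carbinol epimers), via aryllithium 15 (not isolated), via sodium phenoxide 16 (not isolated)
Conditions: 12, n-BuLi (1.05 equiv), THF, −78 °C, 15 min; separately 14 (1.2 equiv), NaH (1.2 equiv), THF, 0 °C; phenoxide solution added to the aryllithium, −78 → 0 °C; aq. NH4Cl
Reagents that add atoms: none
Why: Bromine–lithium exchange at −78 °C outruns deprotonation of the dihydrofuran C–H bonds, and the aryllithium then undergoes 1,2-addition to the aldehyde, whose phenol has been converted beforehand into its sodium salt so that it cannot quench the nucleophile; the carbinol epimers are carried on together because this carbon becomes planar in step 9.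

Step 7
Reactants: 17 3-bromo-2-{[(2R,3R)-3-(3,5-dimethoxyphenyl)-7-methoxy-2-(4-methoxyphenyl)-2,3-dihydro-1-benzofuran-5-yl](hydroxy)methyl}-5-methoxyphenol
Product: 18 3-bromo-2-{[(2R,3R)-3-(3,5-dimethoxyphenyl)-7-methoxy-2-(4-methoxyphenyl)-2,3-dihydro-1-benzofuran-5-yl](4-methylbenzenesulfonyl)methyl}-5-methoxyphenol (both epimers at the sulfonyl-bearing carbon)
Conditions: p-TolSO2H (1.5 equiv), CH2Cl2, 0 °C → rt; used after crystallisation or short filtration
Reagents that add atoms: p-toluenesulfinic acid, Cc1ccc(cc1)S(=O)O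
Why: The same SN1 sulfinate exchange as in step 2, made easy by a cation stabilised by the para ring oxygen of ring B and the ortho and para oxygens of ring A; the weak acid does not touch C2' or C3'.

Step 8
Reactants: 19 (2S,5S)-2,5-dimethylthiolane; 7 4-methoxybenzyl bromide
Product: 20 (2S,5S)-1-[(4-methoxyphenyl)methyl]-2,5-dimethylthiolan-1-ium tetrafluoroborate
Conditions: 19 (1.1 equiv), AgBF4 (1.0 equiv), CH2Cl2, 0 °C → rt, dark; filtration, trituration with Et2O
Reagents that add atoms: silver tetrafluoroborate, [Ag+].F[B-](F)(F)F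
Why: The same silver-assisted SN2 S-alkylation as in step 3, applied to the enantiomeric sulfide.

Step 9
Reactants: 18 3-bromo-2-{[(2R,3R)-3-(3,5-dimethoxyphenyl)-7-methoxy-2-(4-methoxyphenyl)-2,3-dihydro-1-benzofuran-5-yl](4-methylbenzenesulfonyl)methyl}-5-methoxyphenol; 20 (2S,5S)-1-[(4-methoxyphenyl)methyl]-2,5-dimethylthiolan-1-ium tetrafluoroborate
Product: 24 (2S,3S)-4-bromo-3-[(2R,3R)-3-(3,5-dimethoxyphenyl)-7-methoxy-2-(4-methoxyphenyl)-2,3-dihydro-1-benzofuran-5-yl]-6-methoxy-2-(4-methoxyphenyl)-2,3-dihydro-1-benzofuran, via ring A ortho-quinone methide 21 (not isolated), via mirror-image thiolanium benzylide 22 (not isolated), via ring A phenoxide sulfonium betaine 23 (not isolated)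
Conditions: 20 (2 equiv), Cs2CO3 (4 equiv), CH2Cl2/MeCN (4:1), 0 °C → rt
Reagents that add atoms: none
Why: The same base-induced (4+1) quinone methide and sulfonium ylide annulation, now through 21 and the mirror-image ylide 22, whose reagent control should set 2S because the ring B stereocentres are remote from the reacting carbon, while anti addition and 5-exo-tet closure of 23 give the trans ring (3S); 18 has a single phenol, and the isomers that arise from any minor enantiomer of 12 are diastereomers of 24 that are separated here, which upgrades the enantiopurity.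

Step 10
Reactants: 24 (2S,3S)-4-bromo-3-[(2R,3R)-3-(3,5-dimethoxyphenyl)-7-methoxy-2-(4-methoxyphenyl)-2,3-dihydro-1-benzofuran-5-yl]-6-methoxy-2-(4-methoxyphenyl)-2,3-dihydro-1-benzofuran
Product: 25 (2S,3S)-4-bromo-3-[(2R,3R)-3-(3,5-dihydroxyphenyl)-7-hydroxy-2-(4-hydroxyphenyl)-2,3-dihydro-1-benzofuran-5-yl]-2-(4-hydroxyphenyl)-2,3-dihydro-1-benzofuran-6-ol
Conditions: BBr3 (12 equiv), CH2Cl2, −78 → 0 °C; MeOH, then aq. NaHCO3
Reagents that add atoms: none
Why: Lewis-acid O-demethylation (bromide attack on the methyl group of each boron-bound ether) is run before any alkene is present, so no cation–olefin cyclisation can occur, and reversible ionisation of the benzylic C2–O or C2'–O1' bonds can only return the thermodynamically preferred trans rings because C3 and C3' are not touched.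

Step 11
Reactants: 25 (2S,3S)-4-bromo-3-[(2R,3R)-3-(3,5-dihydroxyphenyl)-7-hydroxy-2-(4-hydroxyphenyl)-2,3-dihydro-1-benzofuran-5-yl]-2-(4-hydroxyphenyl)-2,3-dihydro-1-benzofuran-6-ol
Product: 26 (2S,3S)-6-acetoxy-3-[(2R,3R)-7-acetoxy-2-(4-acetoxyphenyl)-3-(3,5-diacetoxyphenyl)-2,3-dihydro-1-benzofuran-5-yl]-2-(4-acetoxyphenyl)-4-bromo-2,3-dihydro-1-benzofuran
Conditions: Ac2O (12 equiv), pyridine, DMAP (cat.), CH2Cl2, 0 °C → rt
Reagents that add atoms: acetic anhydride, CC(=O)OC(C)=O
Why: DMAP-catalysed O-acylation turns the air-sensitive hexaphenol into a stable hexaacetate that can be chromatographed and whose less electron-rich aryl bromide is better suited to oxidative addition.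

Step 12
Reactants: 26 (2S,3S)-6-acetoxy-3-[(2R,3R)-7-acetoxy-2-(4-acetoxyphenyl)-3-(3,5-diacetoxyphenyl)-2,3-dihydro-1-benzofuran-5-yl]-2-(4-acetoxyphenyl)-4-bromo-2,3-dihydro-1-benzofuran; 27 4-ethenylphenyl acetate (4-acetoxystyrene)
Product: 28 (2S,3S)-6-acetoxy-3-[(2R,3R)-7-acetoxy-2-(4-acetoxyphenyl)-3-(3,5-diacetoxyphenyl)-2,3-dihydro-1-benzofuran-5-yl]-2-(4-acetoxyphenyl)-4-[(E)-2-(4-acetoxyphenyl)ethenyl]-2,3-dihydro-1-benzofuran
Conditions: 27 (2 equiv), Pd(OAc)2 (5 mol%), [HP(t-Bu)3]BF4 (10 mol%), Cy2NMe (2 equiv), 1,4-dioxane, 90 °C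
Reagents that add atoms: none
Why: Mizoroki–Heck reaction in which zerovalent palladium carrying the bulky, electron-rich phosphine inserts into the hindered C4–Br bond, and syn insertion of the styrene followed by syn β-hydride elimination gives the E-stilbene; the hindered amine base does not cleave aryl acetates.

Step 13
Reactants: 28 (2S,3S)-6-acetoxy-3-[(2R,3R)-7-acetoxy-2-(4-acetoxyphenyl)-3-(3,5-diacetoxyphenyl)-2,3-dihydro-1-benzofuran-5-yl]-2-(4-acetoxyphenyl)-4-[(E)-2-(4-acetoxyphenyl)ethenyl]-2,3-dihydro-1-benzofuran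
Product: 29 (2S,3S)-3-[(2R,3R)-3-(3,5-dihydroxyphenyl)-7-hydroxy-2-(4-hydroxyphenyl)-2,3-dihydro-1-benzofuran-5-yl]-2-(4-hydroxyphenyl)-4-[(E)-2-(4-hydroxyphenyl)ethenyl]-2,3-dihydro-1-benzofuran-6-ol (CNP0172909.1)
Conditions: K2CO3 (0.5 equiv), degassed MeOH/THF, 0 °C → rt; aq. NH4Cl
Reagents that add atoms: none
Why: Base-catalysed transesterification (methanolysis) removes the seven aryl acetates without acid, so the stilbene cannot cyclise onto ring B, and the trans rings have no site that epimerises under mild carbonate.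

Compound list
1 | 1-bromo-3,5-dimethoxybenzene | COc1cc(Br)cc(OC)c1 | starting material
2 | 5-bromo-2-hydroxy-3-methoxybenzaldehyde | COc1cc(Br)cc(C=O)c1O | starting material
3 | (3,5-dimethoxyphenyl)magnesium bromide | COc1cc([Mg]Br)cc(OC)c1 | intermediate (not isolated)
4 | rac-4-bromo-2-[(3,5-dimethoxyphenyl)(hydroxy)methyl]-6-methoxyphenol | COc1cc(Br)cc(C(O)c2cc(OC)cc(OC)c2)c1O | intermediate
5 | rac-4-bromo-2-[(3,5-dimethoxyphenyl)(4-methylbenzenesulfonyl)methyl]-6-methoxyphenol | COc1cc(Br)cc(C(c2cc(OC)cc(OC)c2)S(=O)(=O)c2ccc(C)cc2)c1O | intermediate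
6 | (2R,5R)-2,5-dimethylthiolane | C[C@@H]1CC[C@@H](C)S1 | starting material
7 | 4-methoxybenzyl bromide | COc1ccc(CBr)cc1 | starting material
8 | (2R,5R)-1-[(4-methoxyphenyl)methyl]-2,5-dimethylthiolan-1-ium tetrafluoroborate | C[C@@H]1CC[C@@H](C)[S+]1Cc1ccc(OC)cc1.F[B-](F)(F)F | intermediate
9 | 4-bromo-6-[(3,5-dimethoxyphenyl)methylidene]-2-methoxycyclohexa-2,4-dien-1-one (alkene geometry not defined) | COC1=CC(Br)=CC(=Cc2cc(OC)cc(OC)c2)C1=O | intermediate (not isolated)
10 | (2R,5R)-2,5-dimethylthiolan-1-ium-1-yl (4-methoxyphenyl)methanide | C[C@@H]1CC[C@@H](C)[S+]1[CH-]c1ccc(OC)cc1 | intermediate (not isolated)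
11 | 4-bromo-2-{(1R,2S)-1-(3,5-dimethoxyphenyl)-2-[(2R,5R)-2,5-dimethylthiolan-1-ium-1-yl]-2-(4-methoxyphenyl)ethyl}-6-methoxyphenolate | COc1cc(Br)cc([C@@H](c2cc(OC)cc(OC)c2)[C@@H](c2ccc(OC)cc2)[S+]2[C@H](C)CC[C@H]2C)c1[O-] | intermediate (not isolated)
12 | (2R,3R)-5-bromo-3-(3,5-dimethoxyphenyl)-7-methoxy-2-(4-methoxyphenyl)-2,3-dihydro-1-benzofuran | Brc1cc(OC)c2c(c1)[C@@H](c1cc(OC)cc(OC)c1)[C@H](c1ccc(OC)cc1)O2 | intermediate
13 | 2-bromo-4,6-dimethoxybenzaldehyde | COc1cc(Br)c(C=O)c(OC)c1 | starting material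
14 | 2-bromo-6-hydroxy-4-methoxybenzaldehyde | COc1cc(O)c(C=O)c(Br)c1 | intermediate
15 | [(2R,3R)-3-(3,5-dimethoxyphenyl)-7-methoxy-2-(4-methoxyphenyl)-2,3-dihydro-1-benzofuran-5-yl]lithium | [Li]c1cc(OC)c2c(c1)[C@@H](c1cc(OC)cc(OC)c1)[C@H](c1ccc(OC)cc1)O2 | intermediate (not isolated)
16 | sodium 3-bromo-2-formyl-5-methoxyphenolate | COc1cc([O-])c(C=O)c(Br)c1.[Na+] | intermediate (not isolated)
17 | 3-bromo-2-{[(2R,3R)-3-(3,5-dimethoxyphenyl)-7-methoxy-2-(4-methoxyphenyl)-2,3-dihydro-1-benzofuran-5-yl](hydroxy)methyl}-5-methoxyphenol (both carbinol epimers) | COc1cc(O)c(C(O)c2cc(OC)c3c(c2)[C@@H](c2cc(OC)cc(OC)c2)[C@H](c2ccc(OC)cc2)O3)c(Br)c1 | intermediate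
18 | 3-bromo-2-{[(2R,3R)-3-(3,5-dimethoxyphenyl)-7-methoxy-2-(4-methoxyphenyl)-2,3-dihydro-1-benzofuran-5-yl](4-methylbenzenesulfonyl)methyl}-5-methoxyphenol (both epimers) | COc1cc(O)c(C(c2cc(OC)c3c(c2)[C@@H](c2cc(OC)cc(OC)c2)[C@H](c2ccc(OC)cc2)O3)S(=O)(=O)c2ccc(C)cc2)c(Br)c1 | intermediate
19 | (2S,5S)-2,5-dimethylthiolane | C[C@H]1CC[C@H](C)S1 | starting material
20 | (2S,5S)-1-[(4-methoxyphenyl)methyl]-2,5-dimethylthiolan-1-ium tetrafluoroborate | C[C@H]1CC[C@H](C)[S+]1Cc1ccc(OC)cc1.F[B-](F)(F)F | intermediate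
21 | 3-bromo-2-{[(2R,3R)-3-(3,5-dimethoxyphenyl)-7-methoxy-2-(4-methoxyphenyl)-2,3-dihydro-1-benzofuran-5-yl]methylidene}-5-methoxycyclohexa-3,5-dien-1-one (alkene geometry not defined) | COC1=CC(=O)C(=Cc2cc(OC)c3c(c2)[C@@H](c2cc(OC)cc(OC)c2)[C@H](c2ccc(OC)cc2)O3)C(Br)=C1 | intermediate (not isolated)
22 | (2S,5S)-2,5-dimethylthiolan-1-ium-1-yl (4-methoxyphenyl)methanide | C[C@H]1CC[C@H](C)[S+]1[CH-]c1ccc(OC)cc1 | intermediate (not isolated)
23 | 3-bromo-2-{(1S,2R)-1-[(2R,3R)-3-(3,5-dimethoxyphenyl)-7-methoxy-2-(4-methoxyphenyl)-2,3-dihydro-1-benzofuran-5-yl]-2-[(2S,5S)-2,5-dimethylthiolan-1-ium-1-yl]-2-(4-methoxyphenyl)ethyl}-5-methoxyphenolate | COc1cc([O-])c([C@H](c2cc(OC)c3c(c2)[C@@H](c2cc(OC)cc(OC)c2)[C@H](c2ccc(OC)cc2)O3)[C@H](c2ccc(OC)cc2)[S+]2[C@@H](C)CC[C@@H]2C)c(Br)c1 | intermediate (not isolated)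
24 | (2S,3S)-4-bromo-3-[(2R,3R)-3-(3,5-dimethoxyphenyl)-7-methoxy-2-(4-methoxyphenyl)-2,3-dihydro-1-benzofuran-5-yl]-6-methoxy-2-(4-methoxyphenyl)-2,3-dihydro-1-benzofuran | Brc1cc(OC)cc2c1[C@H](c1cc(OC)c3c(c1)[C@@H](c1cc(OC)cc(OC)c1)[C@H](c1ccc(OC)cc1)O3)[C@@H](c1ccc(OC)cc1)O2 | intermediate
25 | (2S,3S)-4-bromo-3-[(2R,3R)-3-(3,5-dihydroxyphenyl)-7-hydroxy-2-(4-hydroxyphenyl)-2,3-dihydro-1-benzofuran-5-yl]-2-(4-hydroxyphenyl)-2,3-dihydro-1-benzofuran-6-ol | Brc1cc(O)cc2c1[C@H](c1cc(O)c3c(c1)[C@@H](c1cc(O)cc(O)c1)[C@H](c1ccc(O)cc1)O3)[C@@H](c1ccc(O)cc1)O2 | intermediate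
26 | (2S,3S)-6-acetoxy-3-[(2R,3R)-7-acetoxy-2-(4-acetoxyphenyl)-3-(3,5-diacetoxyphenyl)-2,3-dihydro-1-benzofuran-5-yl]-2-(4-acetoxyphenyl)-4-bromo-2,3-dihydro-1-benzofuran | Brc1cc(OC(C)=O)cc2c1[C@H](c1cc(OC(C)=O)c3c(c1)[C@@H](c1cc(OC(C)=O)cc(OC(C)=O)c1)[C@H](c1ccc(OC(C)=O)cc1)O3)[C@@H](c1ccc(OC(C)=O)cc1)O2 | intermediate
27 | 4-ethenylphenyl acetate (4-acetoxystyrene) | CC(=O)Oc1ccc(C=C)cc1 | starting material
28 | (2S,3S)-6-acetoxy-3-[(2R,3R)-7-acetoxy-2-(4-acetoxyphenyl)-3-(3,5-diacetoxyphenyl)-2,3-dihydro-1-benzofuran-5-yl]-2-(4-acetoxyphenyl)-4-[(E)-2-(4-acetoxyphenyl)ethenyl]-2,3-dihydro-1-benzofuran | CC(=O)Oc1ccc(/C=C/c2cc(OC(C)=O)cc3c2[C@H](c2cc(OC(C)=O)c4c(c2)[C@@H](c2cc(OC(C)=O)cc(OC(C)=O)c2)[C@H](c2ccc(OC(C)=O)cc2)O4)[C@@H](c2ccc(OC(C)=O)cc2)O3)cc1 | intermediate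
29 | (2S,3S)-3-[(2R,3R)-3-(3,5-dihydroxyphenyl)-7-hydroxy-2-(4-hydroxyphenyl)-2,3-dihydro-1-benzofuran-5-yl]-2-(4-hydroxyphenyl)-4-[(E)-2-(4-hydroxyphenyl)ethenyl]-2,3-dihydro-1-benzofuran-6-ol (CNP0172909.1) | Oc1ccc(/C=C/c2cc(O)cc3c2[C@H](c2cc(O)c4c(c2)[C@@H](c2cc(O)cc(O)c2)[C@H](c2ccc(O)cc2)O4)[C@@H](c2ccc(O)cc2)O3)cc1 | target

Total step count: 13. Longest linear sequence: 10 steps (steps 1, 2, 4, 6, 7, 9, 10, 11, 12, 13).

Steps most likely to fail

Step 4. The semi-stabilised ylide may discriminate its two faces poorly in the addition to the quinone methide, the syn approach may compete and give the cis ring, or the phenoxide may be O-benzylated by the sulfonium salt before sulfinate is lost. The fallback avoids ylides and uses carbene C–H insertion; it sets out from 4 and returns at 12. Compound 4 is oxidised with MnO2 in CH2Cl2 to (5-bromo-2-hydroxy-3-methoxyphenyl)(3,5-dimethoxyphenyl)methanone F1. Williamson etherification with 7 (K2CO3, DMF) gives {5-bromo-3-methoxy-2-[(4-methoxyphenyl)methoxy]phenyl}(3,5-dimethoxyphenyl)methanone F2. Condensation with hydrazine hydrate (AcOH cat., EtOH, reflux) gives {5-bromo-3-methoxy-2-[(4-methoxyphenyl)methoxy]phenyl}(3,5-dimethoxyphenyl)methanone hydrazone F3. Oxidation with MnO2 gives 5-bromo-1-[diazo(3,5-dimethoxyphenyl)methyl]-3-methoxy-2-[(4-methoxyphenyl)methoxy]benzene F4, which is not isolated. With 1 mol% of the chiral dirhodium tetracarboxylate Rh2(R-PTAD)4 or its enantiomer (whichever delivers 3'R), the donor/donor carbene inserts into the 4-methoxybenzylic C–H bond and gives (2S,3R)-5-bromo-3-(3,5-dimethoxyphenyl)-7-methoxy-2-(4-methoxyphenyl)-2,3-dihydro-1-benzofuran F5. Brief exposure of this cis isomer to TFA in CH2Cl2 at 0 °C epimerises C2' through reversible ionisation of the O1'–C2' bond and should give trans 12.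

Step 9. Facial selectivity may be poor because the bromine ortho to the exocyclic carbon and the bulky ring B substituent distort the approach of the chiral ylide, or because the existing stereocentres oppose it. The fallback gives up reagent control and relies on separation; it sets out from 18 and returns at 24. Compound 18 is annulated under the same base with the achiral salt 1-[(4-methoxyphenyl)methyl]thiolan-1-ium tetrafluoroborate F6, made from thiolane, 7 and AgBF4. Both trans rings on ring A should form. Because ring B is already enantiopure, 24 and its isomer (2R,3R)-4-bromo-3-[(2R,3R)-3-(3,5-dimethoxyphenyl)-7-methoxy-2-(4-methoxyphenyl)-2,3-dihydro-1-benzofuran-5-yl]-6-methoxy-2-(4-methoxyphenyl)-2,3-dihydro-1-benzofuran F7 are diastereomers and are separated by chromatography or crystallisation.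

Step 12. Alkene insertion at the congested aryl–palladium centre next to C3 may be slow, so that hydrodebromination or loss of acetate groups competes at the temperature required. The fallback builds the stilbene away from the congested centre; it sets out from 26 and returns at 28. Stille coupling of 26 with tributyl(vinyl)stannane (Pd(PPh3)4, toluene, 100 °C) transfers a small vinyl group and gives (2S,3S)-6-acetoxy-3-[(2R,3R)-7-acetoxy-2-(4-acetoxyphenyl)-3-(3,5-diacetoxyphenyl)-2,3-dihydro-1-benzofuran-5-yl]-2-(4-acetoxyphenyl)-4-ethenyl-2,3-dihydro-1-benzofuran F8. Olefin cross-metathesis of this styrene with excess 27 (second-generation Grubbs catalyst, CH2Cl2, 40 °C) should then give the E-stilbene 28.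

Further compounds
F1 | step 4 | (5-bromo-2-hydroxy-3-methoxyphenyl)(3,5-dimethoxyphenyl)methanone | COc1cc(Br)cc(C(=O)c2cc(OC)cc(OC)c2)c1O
F2 | step 4 | {5-bromo-3-methoxy-2-[(4-methoxyphenyl)methoxy]phenyl}(3,5-dimethoxyphenyl)methanone | COc1ccc(COc2c(OC)cc(Br)cc2C(=O)c2cc(OC)cc(OC)c2)cc1
F3 | step 4 | {5-bromo-3-methoxy-2-[(4-methoxyphenyl)methoxy]phenyl}(3,5-dimethoxyphenyl)methanone hydrazone | COc1ccc(COc2c(OC)cc(Br)cc2C(=NN)c2cc(OC)cc(OC)c2)cc1
F4 | step 4 | 5-bromo-1-[diazo(3,5-dimethoxyphenyl)methyl]-3-methoxy-2-[(4-methoxyphenyl)methoxy]benzene | COc1ccc(COc2c(OC)cc(Br)cc2C(=[N+]=[N-])c2cc(OC)cc(OC)c2)cc1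
F5 | step 4 | (2S,3R)-5-bromo-3-(3,5-dimethoxyphenyl)-7-methoxy-2-(4-methoxyphenyl)-2,3-dihydro-1-benzofuran | Brc1cc(OC)c2c(c1)[C@@H](c1cc(OC)cc(OC)c1)[C@@H](c1ccc(OC)cc1)O2
F6 | step 9 | 1-[(4-methoxyphenyl)methyl]thiolan-1-ium tetrafluoroborate | COc1ccc(C[S+]2CCCC2)cc1.F[B-](F)(F)F
F7 | step 9 | (2R,3R)-4-bromo-3-[(2R,3R)-3-(3,5-dimethoxyphenyl)-7-methoxy-2-(4-methoxyphenyl)-2,3-dihydro-1-benzofuran-5-yl]-6-methoxy-2-(4-methoxyphenyl)-2,3-dihydro-1-benzofuran | Brc1cc(OC)cc2c1[C@@H](c1cc(OC)c3c(c1)[C@@H](c1cc(OC)cc(OC)c1)[C@H](c1ccc(OC)cc1)O3)[C@H](c1ccc(OC)cc1)O2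
F8 | step 12 | (2S,3S)-6-acetoxy-3-[(2R,3R)-7-acetoxy-2-(4-acetoxyphenyl)-3-(3,5-diacetoxyphenyl)-2,3-dihydro-1-benzofuran-5-yl]-2-(4-acetoxyphenyl)-4-ethenyl-2,3-dihydro-1-benzofuran | C=Cc1cc(OC(C)=O)cc2c1[C@H](c1cc(OC(C)=O)c3c(c1)[C@@H](c1cc(OC(C)=O)cc(OC(C)=O)c1)[C@H](c1ccc(OC(C)=O)cc1)O3)[C@@H](c1ccc(OC(C)=O)cc1)O2
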